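The bond shared by the cyclopentane and the cycloheptanone joins the tertiary carbinol carbon (C5) to the α-carbon (C1) of the ring ketone (C10): a β-hydroxy ketone. Both rings therefore close in one transannular aldol of a ten-membered 1,6-diketone, itself unveiled by ozonolysis of the tetrasubstituted C5=C10 alkene of a 6-6 octalin built from (R)-pulegone and a Shi epoxide. The key step exploits the secondary hydroxyl (C3) lying 1,4 to C10: its transient five-membered hemiketal and bridged enol ether make C1 the only nucleophile and direct the face of the C5 carbonyl; C1 is finally equilibrated to the trans-fused ketone.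

Key step: step 11

Remark on locants: cyclopentane = C1 (ring-fusion CH), C2, C3 (CHOH), C4 (CMe2), C5 (ring-fusion C–OH); cycloheptanone = C5, C6, C7, C8 (CHMe), C9 (quaternary), C10 (C=O), C1; side chain C11–C12, butenolide C13–C16. The same locants are used for all precursors.

Step 1
Reactants: 1 (R)-(+)-pulegone; 2 2,2,2-trifluoroethyl formate
Product: 3 (3R)-2-(hydroxymethylidene)-3-methyl-6-(propan-2-ylidene)cyclohexan-1-one
Conditions: LiN(iPr)2 (LDA), THF, −78 °C; then 2, −78 → 0 °C; aq. NH4Cl
Reagents that add atoms: 2,2,2-trifluoroethyl formate, O=COCC(F)(F)F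
Why: Kinetic deprotonation of the enone occurs at its only α′-methylene (C9) and the enolate is C-formylated by the activated formate (crossed Claisen condensation), the product being held as its stable β-keto-aldehyde enolate; the chiral-pool C8 methyl centre is not touched.

Step 2
Reactants: 3; 4 iodomethane
Product: 5 (1S,6R)-1,6-dimethyl-2-oxo-3-(propan-2-ylidene)cyclohexane-1-carbaldehyde
Conditions: K2CO3, acetone, 23 °C
Reagents that add atoms: iodomethane, CI
Why: C-Alkylation of the soft potassium enolate of the hydroxymethylene ketone builds the quaternary C9, the electrophile entering anti to the pseudo-axial C8 methyl (A(1,3) strain with the exocyclic enolate carbon), so the new methyl should be trans and the formyl group cis to the C8 methyl.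

Step 3
Reactants: 5; 6 methyltriphenylphosphonium bromide
Product: 7 (2R,3R)-2-ethenyl-2,3-dimethyl-6-(propan-2-ylidene)cyclohexan-1-one
Conditions: 6, KN(SiMe3)2 (KHMDS), THF, 0 °C; then 5, −78 → 0 °C
Reagents that add atoms: methyltriphenylphosphonium bromide, C[P+](c1ccccc1)(c1ccccc1)c1ccccc1.[Br-]
Why: Wittig methylenation is chemoselective for the non-enolisable aldehyde over the hindered cross-conjugated ketone and turns the formyl group into the C11=C12 vinyl group without affecting C9.

Step 4
Reactants: 7; 8 water
Product: 9 (2R,3R)-2-ethenyl-2,3-dimethylcyclohexan-1-one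
Conditions: 3 M aq. HCl, 1,4-dioxane, 100 °C (acetone distilled off)
Reagents that add atoms: none
Why: Acid-catalysed conjugate hydration and retro-aldol cleavage (the classical pulegone to 3-methylcyclohexanone degradation) removes the isopropylidene blocking group as acetone and frees the C5 methylene; C9 is quaternary and C8 is β to the carbonyl, so neither centre can epimerise.

Step 5
Reactants: 9; 10 N-phenylbis(trifluoromethanesulfonimide)
Product: 11 (5R,6R)-6-ethenyl-5,6-dimethylcyclohex-1-en-1-yl trifluoromethanesulfonate
Conditions: KN(SiMe3)2 (KHMDS), THF, −78 °C; then 10, −78 → 0 °C; aq. NH4Cl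
Reagents that add atoms: N-phenylbis(trifluoromethanesulfonimide), O=S(=O)(N(c1ccccc1)S(=O)(=O)C(F)(F)F)C(F)(F)F
Why: The ketone can enolise only towards C5 because C9 is quaternary, so O-sulfonylation of the potassium enolate gives a single enol triflate with the C10=C5 double bond.

Step 6
Reactants: 11; 12 5-bromo-2-methylpent-2-ene
Product: 13 (3R,4R)-3-ethenyl-3,4-dimethyl-2-(4-methylpent-3-en-1-yl)cyclohex-1-ene
Conditions: 12, Zn dust, LiCl, THF, 50 °C; then 11, PdCl2(dppf) (5 mol%), THF, 50 °C
Reagents that add atoms: 5-bromo-2-methylpent-2-ene, CC(C)=CCCBr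
Why: Negishi sp2–sp3 cross-coupling of the alkenyl triflate with the primary alkylzinc bromide (formed by LiCl-assisted zinc insertion) makes the C10–C1 bond, the bidentate dppf ligand suppressing β-hydride elimination while the vinyl and trisubstituted alkenes remain inert.

Step 7
Reactants: 13; 14 potassium peroxymonosulfate (KHSO5, active component of Oxone)
Product: 15 (3S)-3-{2-[(5R,6R)-6-ethenyl-5,6-dimethylcyclohex-1-en-1-yl]ethyl}-2,2-dimethyloxirane
Conditions: L-fructose-derived Shi ketone (enantiomer of the usual catalyst, 30 mol%), Oxone (KHSO5), K2CO3, Bu4NHSO4, MeCN–dimethoxymethane / aq. Na2B4O7–Na2EDTA buffer (pH 10.5), 0 °C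
Reagents that add atoms: potassium peroxymonosulfate, [K+].[O-]S(=O)(=O)OO
Why: Shi asymmetric epoxidation by the chiral dioxirane should be fastest at the unhindered electron-rich chain alkene (the ring alkene is shielded by quaternary C9 and the vinyl group is a slow monosubstituted substrate), and the L-fructose-derived ketone sets the (S) configuration at C3 by reagent control through the spiro transition state.

Step 8
Reactants: 15; 16 4-bromofuran-2(5H)-one
Product: 18 4-(2-{(1R,6R)-2-[2-((2S)-3,3-dimethyloxiran-2-yl)ethyl]-1,6-dimethylcyclohex-2-en-1-yl}ethyl)furan-2(5H)-one, via B-alkyl-9-BBN borane 17 (not isolated)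
Conditions: 9-BBN dimer, THF, 23 °C; then 16, PdCl2(dppf) (5 mol%), AsPh3, Cs2CO3, DMF–THF–H2O, 23 °C
Reagents that add atoms: 4-bromofuran-2(5H)-one, BrC1=CC(=O)OC1
Why: 9-BBN hydroborates only the terminal vinyl group (anti-Markovnikov) and the resulting B-alkylborane undergoes B-alkyl Suzuki–Miyaura coupling with the β-bromobutenolide under mild carbonate conditions that spare the epoxide, completing the C11–C12–butenolide side chain.

Step 9
Reactants: 18
Product: 19 4-{2-[(1R,2R,6S)-6-hydroxy-1,2,5,5-tetramethyl-1,2,3,4,5,6,7,8-octahydronaphthalen-1-yl]ethyl}furan-2(5H)-one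
Conditions: MeAlCl2 (2.5 equiv), CH2Cl2, −78 °C; aq. potassium sodium tartrate (KNaC4H4O6)
Reagents that add atoms: none
Why: Lewis-acid-triggered epoxy-olefin cyclisation: the epoxide ionises at tertiary C4, C5 of the ring alkene attacks it through a chair-like six-membered transition state, and the tertiary C10 cation loses the axial C5 proton to give the thermodynamically preferred tetrasubstituted C5=C10 alkene, the C3 centre being carried over with retention because its C–O bond is not broken.

Step 10
Reactants: 19; 20 ozone
Product: 22 4-{2-[(1R,2R,7S)-7-hydroxy-1,2,6,6-tetramethyl-5,10-dioxocyclodecyl]ethyl}furan-2(5H)-one, via ozonide 21 (not isolated)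
Conditions: O3, CH2Cl2, −78 °C (Sudan red 7B end-point); then Me2S, −78 → 23 °C
Reagents that add atoms: ozone, [O-][O+]=O
Why: Ozone reacts far faster with the electron-rich tetrasubstituted alkene than with the electron-poor conjugated butenolide, and reductive work-up of the ozonide unveils the ten-membered 5,10-diketone with C3, C8 and C9 untouched.

Step 11
Reactants: 22; 8 water (on quench)
Product: 25 4-{2-[(2S,3aR,5R,6R,8aS)-2,8a-dihydroxy-1,1,5,6-tetramethyl-4-oxodecahydroazulen-5-yl]ethyl}furan-2(5H)-one, via hemiketal 23 (not isolated), via bridged enol ether 24 (not isolated)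
Conditions: pyridinium p-toluenesulfonate (10 mol%), 4 Å molecular sieves, CH2Cl2, 23 °C; then BF3·OEt2 (1.5 equiv), −78 → −40 °C; then sat. aq. NaHCO3
Reagents that add atoms: water, O
Why: The C3 hydroxyl adds to C10 to give the five-membered hemiketal, which is dehydrated to the cyclic enol ether (C10=C1), whose C1 then adds across the ring to the BF3-activated C5 ketone; the resulting tricyclic oxocarbenium ion is hydrolysed on quench back to the C10 ketone and the free C3 hydroxyl. The closest known reaction types are the transannular aldolisation of cyclodecane-1,6-diones to hydroazulenones and the Lewis-acid (Mukaiyama/Prins-type) addition of enol ethers to ketones. The new C1–C5 bond closes the cyclopentane in a 5-(enolexo)-exo-trig mode and the cycloheptanone in a 7-(enolendo)-exo-trig mode in the same event. At C5 the temporary O3–C10 bridge holds C10 on the O3 face of the forming cyclopentane and the three-carbon link C6–C7–C8 to C9 can only close on that same (endo) face, so the C5 hydroxyl should end anti to the C3 hydroxyl as in the target; C1 is necessarily formed with C10 syn to O3 (cis-fused, the C1 epimer of the target) and is corrected in step 12. The step needs regioselectivity between two similarly hindered ketones (C1 onto C5, not C6 onto C10), which is secured because only C10 can form an enol ether through a five-membered ring with the C3 oxygen and C9 is quaternary; it also needs the tertiary aldol to survive, hence the low temperature and buffered quench.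

Step 12
Reactants: 25
Product: 26 4-{2-[(2S,3aS,5R,6R,8aS)-2,8a-dihydroxy-1,1,5,6-tetramethyl-4-oxodecahydroazulen-5-yl]ethyl}furan-2(5H)-one (target)
Conditions: DBU (0.3 equiv), toluene, 23 → 50 °C
Reagents that add atoms: none
Why: The C1 hydrogen is α to the C10 ketone, so amidine-base enolisation should equilibrate the ring fusion to the trans-fused bicyclo[5.3.0]decan-2-one expected to be thermodynamically preferred, in which C10 and the C3 oxygen are trans on the cyclopentane so the hemiketal cannot re-form; C3, C5, C8 and C9 are not enolisable and keep their configuration.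

Compound list
1 | (R)-(+)-pulegone | C[C@@H]1CCC(=C(C)C)C(=O)C1 | starting material
2 | 2,2,2-trifluoroethyl formate | O=COCC(F)(F)F | starting material
3 | (3R)-2-(hydroxymethylidene)-3-methyl-6-(propan-2-ylidene)cyclohexan-1-one | C[C@@H]1CCC(=C(C)C)C(=O)C1=CO | intermediate
4 | iodomethane | CI | starting material
5 | (1S,6R)-1,6-dimethyl-2-oxo-3-(propan-2-ylidene)cyclohexane-1-carbaldehyde (formyl cis to the C8 methyl) | C[C@@H]1CCC(=C(C)C)C(=O)[C@]1(C)C=O | intermediate
6 | methyltriphenylphosphonium bromide | C[P+](c1ccccc1)(c1ccccc1)c1ccccc1.[Br-] | starting material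
7 | (2R,3R)-2-ethenyl-2,3-dimethyl-6-(propan-2-ylidene)cyclohexan-1-one | C[C@@H]1CCC(=C(C)C)C(=O)[C@]1(C)C=C | intermediate
8 | water | O | starting material
9 | (2R,3R)-2-ethenyl-2,3-dimethylcyclohexan-1-one | C[C@@H]1CCCC(=O)[C@]1(C)C=C | intermediate
10 | N-phenylbis(trifluoromethanesulfonimide) | O=S(=O)(N(c1ccccc1)S(=O)(=O)C(F)(F)F)C(F)(F)F | starting material
11 | (5R,6R)-6-ethenyl-5,6-dimethylcyclohex-1-en-1-yl trifluoromethanesulfonate | C[C@@H]1CCC=C(OS(=O)(=O)C(F)(F)F)[C@]1(C)C=C | intermediate
12 | 5-bromo-2-methylpent-2-ene | CC(C)=CCCBr | starting material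
13 | (3R,4R)-3-ethenyl-3,4-dimethyl-2-(4-methylpent-3-en-1-yl)cyclohex-1-ene | C[C@@H]1CCC=C(CCC=C(C)C)[C@]1(C)C=C | intermediate
14 | potassium peroxymonosulfate (KHSO5, active component of Oxone) | [K+].[O-]S(=O)(=O)OO | starting material
15 | (3S)-3-{2-[(5R,6R)-6-ethenyl-5,6-dimethylcyclohex-1-en-1-yl]ethyl}-2,2-dimethyloxirane | C[C@@H]1CCC=C(CC[C@@H]2OC2(C)C)[C@]1(C)C=C | intermediate
16 | 4-bromofuran-2(5H)-one | BrC1=CC(=O)OC1 | starting material
17 | B-alkyl-9-BBN borane from hydroboration of the vinyl group of 15 (boron on C12) | C[C@@H]1CCC=C(CC[C@@H]2OC2(C)C)[C@]1(C)CCB1C2CCCC1CCC2 | intermediate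
18 | 4-(2-{(1R,6R)-2-[2-((2S)-3,3-dimethyloxiran-2-yl)ethyl]-1,6-dimethylcyclohex-2-en-1-yl}ethyl)furan-2(5H)-one | C[C@@H]1CCC=C(CC[C@@H]2OC2(C)C)[C@]1(C)CCC1=CC(=O)OC1 | intermediate
19 | 4-{2-[(1R,2R,6S)-6-hydroxy-1,2,5,5-tetramethyl-1,2,3,4,5,6,7,8-octahydronaphthalen-1-yl]ethyl}furan-2(5H)-one (C5=C10 octalin) | C[C@@H]1CCC2=C(CC[C@H](O)C2(C)C)[C@]1(C)CCC1=CC(=O)OC1 | intermediate
20 | ozone | [O-][O+]=O | starting material
21 | ozonide (1,2,4-trioxolane bridging C5 and C10 of the ten-membered ring; mixture at C5/C10) | C[C@@H]1CCC23OOC(O2)(CC[C@H](O)C3(C)C)[C@]1(C)CCC1=CC(=O)OC1 | intermediate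
22 | 4-{2-[(1R,2R,7S)-7-hydroxy-1,2,6,6-tetramethyl-5,10-dioxocyclodecyl]ethyl}furan-2(5H)-one | C[C@@H]1CCC(=O)C(C)(C)[C@@H](O)CCC(=O)[C@]1(C)CCC1=CC(=O)OC1 | intermediate
23 | hemiketal of 22 (C3–O–C10 tetrahydrofuran-2-ol; C10 epimers) | C[C@@H]1CCC(=O)C(C)(C)[C@@H]2CCC(O)(O2)[C@]1(C)CCC1=CC(=O)OC1 | intermediate
24 | bridged enol ether of 22 (4,5-dihydrofuran with C10=C1, C5 ketone intact) | C[C@@H]1CCC(=O)C(C)(C)[C@@H]2CC=C(O2)[C@]1(C)CCC1=CC(=O)OC1 | intermediate
25 | 4-{2-[(2S,3aR,5R,6R,8aS)-2,8a-dihydroxy-1,1,5,6-tetramethyl-4-oxodecahydroazulen-5-yl]ethyl}furan-2(5H)-one (cis-fused C1 epimer of the target) | C[C@@H]1CC[C@]2(O)[C@@H](C[C@H](O)C2(C)C)C(=O)[C@]1(C)CCC1=CC(=O)OC1 | intermediate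
26 | 4-{2-[(2S,3aS,5R,6R,8aS)-2,8a-dihydroxy-1,1,5,6-tetramethyl-4-oxodecahydroazulen-5-yl]ethyl}furan-2(5H)-one (CNP0077405.3) | C[C@@H]1CC[C@]2(O)[C@H](C[C@H](O)C2(C)C)C(=O)[C@]1(C)CCC1=CC(=O)OC1 | target

Total step count: 12.
Longest linear sequence: 12 steps (1 → 26); all other inputs are commercial reagents.

Steps most likely to fail

Step 11 (key step). The bridged enol ether may not engage the C5 carbonyl because strain builds up in the oxanorbornane-type oxocarbenium ion, or the tertiary aldol may dehydrate under Lewis acid. The fallback sets out from 19 and abandons the hemiketal tether in favour of the classical base-mediated, reversible transannular aldolisation of a cyclodecane-1,6-dione. The C3 hydroxyl is silylated (TBSOTf, 2,6-lutidine, CH2Cl2) to give the silyl ether F1. Ozonolysis as in step 10 gives the silyloxy diketone F2, which can neither form a hemiketal nor undergo retro-aldol cleavage at C3–C4. Treatment with KOtBu (0.2 equiv) in t-BuOH/THF at 0 → 23 °C should let the aldol, its reverse and the C1 enolisation equilibrate to the trans-fused silyl ether F3. HF·pyridine in MeCN removes the silyl group and the route is rejoined at 26.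

Step 9. The C10 cation may lose a C1 proton instead of the C5 proton, or be captured internally by the C3 oxygen. The fallback sets out from 18 and separates ring closure from placement of the double bond. The cyclisation is run under kinetic control (MeAlCl2, −78 °C, early quench) and accepted as the trisubstituted C1=C10 isomer F4 (C5–H retained, either C5 epimer). The double bond is then moved into the ring fusion by rhodium-hydride addition–elimination with RhCl3·3H2O in ethanol at 70 °C, which should lead to the most substituted alkene, and the route is rejoined at 19.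

Step 12. Equilibration at C1 may stall, or base may reopen the aldol to the macrocycle, which with a free C3 hydroxyl can fragment irreversibly by retro-aldol cleavage of C3–C4. The fallback sets out from 25. TESCl and imidazole in DMF silylate the secondary C3 hydroxyl selectively to give F5. With the C3 oxygen blocked the fragmentation is impossible, so equilibration can be driven under stronger, fully reversible conditions (KOtBu, t-BuOH, 23 °C; enolisation or retro-aldol/aldol) to the trans-fused silyl ether F6. HF·pyridine in MeCN then gives 26.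

Further compounds
F1 | step 11 | tert-butyldimethylsilyl ether of 19 (C3–OTBS octalin) | C[C@@H]1CCC2=C(CC[C@H](O[Si](C)(C)C(C)(C)C)C2(C)C)[C@]1(C)CCC1=CC(=O)OC1
F2 | step 11 | tert-butyldimethylsilyl ether of 22 (C3–OTBS ten-membered 5,10-diketone) | C[C@@H]1CCC(=O)C(C)(C)[C@@H](O[Si](C)(C)C(C)(C)C)CCC(=O)[C@]1(C)CCC1=CC(=O)OC1
F3 | step 11 | C3 tert-butyldimethylsilyl ether of 26 (trans-fused) | C[C@@H]1CC[C@]2(O)[C@H](C[C@H](O[Si](C)(C)C(C)(C)C)C2(C)C)C(=O)[C@]1(C)CCC1=CC(=O)OC1
F4 | step 9 | C1=C10 alkene isomer of 19 (C5–H, either epimer) | C[C@@H]1CCC2C(=CC[C@H](O)C2(C)C)[C@]1(C)CCC1=CC(=O)OC1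
F5 | step 12 | C3 triethylsilyl ether of 25 (cis-fused) | C[C@@H]1CC[C@]2(O)[C@@H](C[C@H](O[Si](CC)(CC)CC)C2(C)C)C(=O)[C@]1(C)CCC1=CC(=O)OC1
F6 | step 12 | C3 triethylsilyl ether of 26 (trans-fused) | C[C@@H]1CC[C@]2(O)[C@H](C[C@H](O[Si](CC)(CC)CC)C2(C)C)C(=O)[C@]1(C)CCC1=CC(=O)OC1
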